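**Retrosynthetic overview**

- The target is reached by deallylation of the ring B phenol and, before that, C-prenylation at C8, the only free carbon of ring A in a 6-aroyl-5,7-dihydroxy-2,2-dimethyl-2H-chromene.
- The pyran ring is cut at C4–C4a and C2–C3. C3=C4 becomes acetylene, and O1–C2(CH3)2 becomes a tertiary α-aryloxy radical released from the N-acyloxyphthalimide of an aryloxyisobutyric acid; this reverses the polarity of the ketal-level carbon C2.
- Enabling feature: C2 is a quaternary, O1-bound carbon with two methyls (a tertiary α-oxygen radical with a carboxyl handle, no stereocentre). C3=C4 is an unsubstituted cis CH=CH. C4a is a C–H ortho to O1, and before prenylation ring A has a mirror plane through C6 and C8a, so both ortho carbons are the same.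
- The radical precursor comes from selective O-alkylation of the 4-OH (para to C=O) of a 2,4,6-trihydroxybenzophenone, itself made by Houben–Hoesch acylation of phloroglucinol with 4-(allyloxy)benzonitrile.
- Ring order: rings A and B are bought as arenes and joined first; the pyran ring is the only ring formed (step 6).

Key step: step 6

Remark on the chemistry: the target is achiral (C2 carries two methyl groups and the C3=C4 double bond is cis by ring constraint), so no stereocentre has to be set. 4-(Allyloxy)benzonitrile is prepared in step 1 rather than assumed to be purchasable.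

**Route**

Step 1
Reactants: 1 4-hydroxybenzonitrile; 2 allyl bromide (3-bromoprop-1-ene)
Product: 3 4-(allyloxy)benzonitrile
Conditions: K2CO3, acetone, reflux
Reagents that add atoms: allyl bromide, C=CCBr
Why: Williamson ether synthesis; the phenoxide of a para-cyanophenol should be alkylated cleanly at oxygen by a primary allylic bromide.

Step 2
Reactants: 3 4-(allyloxy)benzonitrile; 4 phloroglucinol (benzene-1,3,5-triol, anhydrous)
Product: 6 [4-(allyloxy)phenyl](2,4,6-trihydroxyphenyl)methanone, via ketiminium chloride 5 (not isolated)
Conditions: ZnCl2 (0.3 equiv), HCl (g), Et2O, 0 °C; then H2O, 100 °C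
Reagents that add atoms: phloroglucinol, Oc1cc(O)cc(O)c1; water, O
Why: Houben–Hoesch acylation: the HCl/ZnCl2-activated nitrile should be attacked once by the symmetric, very nucleophilic phloroglucinol (the ketiminium salt deactivates the ring against a second acylation), and hot water then hydrolyses the salt to the ketone, the allyl aryl ether being inert to HCl in ether.

Step 3
Reactants: 6 [4-(allyloxy)phenyl](2,4,6-trihydroxyphenyl)methanone; 7 ethyl 2-bromo-2-methylpropanoate
Product: 8 ethyl 2-{4-[4-(allyloxy)benzoyl]-3,5-dihydroxyphenoxy}-2-methylpropanoate
Conditions: K2CO3 (1.2 equiv), DMF, 70 °C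
Reagents that add atoms: ethyl 2-bromo-2-methylpropanoate, CCOC(=O)C(C)(C)Br
Why: Williamson-type O-alkylation with an α-bromoisobutyrate (the fibrate ether synthesis); with a limited amount of carbonate only the non-chelated 4-OH para to the carbonyl should be ionised, the two ortho OH groups being tied up in hydrogen bonds to the ketone.

Step 4
Reactants: 8 ethyl 2-{4-[4-(allyloxy)benzoyl]-3,5-dihydroxyphenoxy}-2-methylpropanoate
Product: 9 2-{4-[4-(allyloxy)benzoyl]-3,5-dihydroxyphenoxy}-2-methylpropanoic acid
Conditions: LiOH, THF/MeOH/H2O, 45 °C; then 1 M HCl
Reagents that add atoms: lithium hydroxide, [Li+].[OH-]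
Why: Saponification of the hindered ester; the aryl ethers, the benzophenone and the allyl group are inert to aqueous hydroxide, and acidification should return the free acid.

Step 5
Reactants: 9 2-{4-[4-(allyloxy)benzoyl]-3,5-dihydroxyphenoxy}-2-methylpropanoic acid; 10 N-hydroxyphthalimide
Product: 11 1,3-dioxoisoindolin-2-yl 2-{4-[4-(allyloxy)benzoyl]-3,5-dihydroxyphenoxy}-2-methylpropanoate
Conditions: DIC, DMAP (cat.), CH2Cl2, 0 °C → 25 °C
Reagents that add atoms: N-hydroxyphthalimide, ON1C(=O)c2ccccc2C1=O
Why: Steglich-type carbodiimide esterification to the N-acyloxyphthalimide (redox-active ester), a class well known for aryloxyisobutyric acids; the chelated ortho phenols are too weakly nucleophilic to compete with N-hydroxyphthalimide.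

Step 6
Reactants: 11 1,3-dioxoisoindolin-2-yl 2-{4-[4-(allyloxy)benzoyl]-3,5-dihydroxyphenoxy}-2-methylpropanoate; 12 acetylene (ethyne)
Product: 15 [4-(allyloxy)phenyl](5,7-dihydroxy-2,2-dimethyl-2H-chromen-6-yl)methanone, via tertiary α-aryloxyalkyl radical 13 (not isolated), via vinyl radical 14 (not isolated)
Conditions: acetylene (1 atm), fac-Ir(ppy)3 (1 mol%), MeCN (degassed), blue LEDs (450 nm), 25 °C
Reagents that add atoms: acetylene, C#C
Why: Proposed new method: the excited fac-Ir(ppy)3 should reduce the N-acyloxyphthalimide of 11 by single-electron transfer, and loss of CO2 and phthalimide anion gives the nucleophilic tertiary α-aryloxy radical 13, which should add to acetylene (C2–C3 bond) to give the σ-vinyl radical 14; 14 should then attack the free ortho carbon of ring A (C4–C4a bond), and the resulting cyclohexadienyl radical should be oxidised by the tetravalent iridium formed in the first electron transfer and give its proton to phthalimide anion, so that the cycle is redox-neutral. The closest known reaction types are the photoredox annulation of N-aryl α-aminoalkyl radicals with electron-poor alkenes to tetrahydroquinolines, the radical cyclisation of aryl propargyl ethers to 2H-chromenes through the same kind of vinyl radical, and the photoredox addition of α-oxyalkyl radicals to acetylene gas; decarboxylative generation of this very type of radical from aryloxyisobutyric redox-active esters is established. The pyran ring closes by a 6-endo ortho-cyclisation of the vinyl radical onto the arene (homolytic aromatic substitution), and the new double bond is cis because it lies in the six-membered ring. No stereocentre is formed, since C2 carries two methyl groups. The step needs ortho rather than ipso attack and addition to acetylene faster than electron transfer to or from 13: the two ortho positions of 11 are equivalent by symmetry so only one chromene can form, ipso attack gives a spiro radical that can only revert, the gem-dimethyl group favours ring closure, and acetonitrile saturated with acetylene (a poor hydrogen donor, high alkyne concentration against a very low concentration of oxidised catalyst) should protect 13 and 14 from side reactions.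

Step 7
Reactants: 15 [4-(allyloxy)phenyl](5,7-dihydroxy-2,2-dimethyl-2H-chromen-6-yl)methanone; 16 prenyl bromide (1-bromo-3-methylbut-2-ene)
Product: 17 [4-(allyloxy)phenyl][5,7-dihydroxy-2,2-dimethyl-8-(3-methylbut-2-en-1-yl)-2H-chromen-6-yl]methanone
Conditions: prenyl bromide (1.1 equiv), 10% aq KOH, 0 °C → 25 °C
Reagents that add atoms: prenyl bromide, CC(C)=CCBr
Why: C-alkylation of an acylphloroglucinol phenoxide with an allylic bromide in water, a standard way to C-prenylate such rings; C8 is the only unsubstituted carbon of ring A (ortho to O7, para to O5), and the aqueous medium solvates the phenoxide oxygens and so should favour attack through carbon.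

Step 8
Reactants: 17 [4-(allyloxy)phenyl][5,7-dihydroxy-2,2-dimethyl-8-(3-methylbut-2-en-1-yl)-2H-chromen-6-yl]methanone
Product: 18 vismiaphenone E, [5,7-dihydroxy-2,2-dimethyl-8-(3-methylbut-2-en-1-yl)-2H-chromen-6-yl](4-hydroxyphenyl)methanone
Conditions: Pd(PPh3)4 (5 mol%), morpholine, THF, 25 °C
Reagents that add atoms: none
Why: Tsuji–Trost deallylation: zerovalent palladium should ionise the unhindered allyl aryl ether to a π-allyl complex that morpholine captures, while the C-prenyl group and the hindered tertiary cyclic ether of the chromene stay untouched at 25 °C.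

**Compound list**

1 | 4-hydroxybenzonitrile | N#Cc1ccc(O)cc1 | starting material
2 | allyl bromide (3-bromoprop-1-ene) | C=CCBr | starting material
3 | 4-(allyloxy)benzonitrile | N#Cc1ccc(OCC=C)cc1 | intermediate
4 | phloroglucinol (benzene-1,3,5-triol) | Oc1cc(O)cc(O)c1 | starting material
5 | [4-(allyloxy)phenyl](2,4,6-trihydroxyphenyl)methaniminium chloride (ketiminium chloride) | [Cl-].[NH2+]=C(c1ccc(OCC=C)cc1)c1c(O)cc(O)cc1O | intermediate
6 | [4-(allyloxy)phenyl](2,4,6-trihydroxyphenyl)methanone | C=CCOc1ccc(cc1)C(=O)c1c(O)cc(O)cc1O | intermediate
7 | ethyl 2-bromo-2-methylpropanoate | CCOC(=O)C(C)(C)Br | starting material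
8 | ethyl 2-{4-[4-(allyloxy)benzoyl]-3,5-dihydroxyphenoxy}-2-methylpropanoate | CCOC(=O)C(C)(C)Oc1cc(O)c(c(O)c1)C(=O)c1ccc(OCC=C)cc1 | intermediate
9 | 2-{4-[4-(allyloxy)benzoyl]-3,5-dihydroxyphenoxy}-2-methylpropanoic acid | OC(=O)C(C)(C)Oc1cc(O)c(c(O)c1)C(=O)c1ccc(OCC=C)cc1 | intermediate
10 | N-hydroxyphthalimide | ON1C(=O)c2ccccc2C1=O | starting material
11 | 1,3-dioxoisoindolin-2-yl 2-{4-[4-(allyloxy)benzoyl]-3,5-dihydroxyphenoxy}-2-methylpropanoate | O=C(ON1C(=O)c2ccccc2C1=O)C(C)(C)Oc1cc(O)c(c(O)c1)C(=O)c1ccc(OCC=C)cc1 | intermediate
12 | acetylene (ethyne) | C#C | starting material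
13 | 2-{4-[4-(allyloxy)benzoyl]-3,5-dihydroxyphenoxy}propan-2-yl radical | C[C](C)Oc1cc(O)c(c(O)c1)C(=O)c1ccc(OCC=C)cc1 | intermediate
14 | 3-{4-[4-(allyloxy)benzoyl]-3,5-dihydroxyphenoxy}-3-methylbut-1-en-1-yl radical | [CH]=CC(C)(C)Oc1cc(O)c(c(O)c1)C(=O)c1ccc(OCC=C)cc1 | intermediate
15 | [4-(allyloxy)phenyl](5,7-dihydroxy-2,2-dimethyl-2H-chromen-6-yl)methanone | C=CCOc1ccc(cc1)C(=O)c1c(O)cc2OC(C)(C)C=Cc2c1O | intermediate
16 | prenyl bromide (1-bromo-3-methylbut-2-ene) | CC(C)=CCBr | starting material
17 | [4-(allyloxy)phenyl][5,7-dihydroxy-2,2-dimethyl-8-(3-methylbut-2-en-1-yl)-2H-chromen-6-yl]methanone | C=CCOc1ccc(cc1)C(=O)c1c(O)c(CC=C(C)C)c2OC(C)(C)C=Cc2c1O | intermediate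
18 | vismiaphenone E, [5,7-dihydroxy-2,2-dimethyl-8-(3-methylbut-2-en-1-yl)-2H-chromen-6-yl](4-hydroxyphenyl)methanone (achiral) | CC(C)=CCc1c(O)c(C(=O)c2ccc(O)cc2)c(O)c2c1OC(C)(C)C=C2 | target

**Step count and risks**

Total step count: 8. Longest linear sequence: 8 steps (from 4-hydroxybenzonitrile; the other inputs are bought).

Steps most likely to fail:

1. Step 6 (proposed new method). The tertiary radical may be oxidised to the oxocarbenium ion before it meets acetylene, which would end in loss of the side chain. The vinyl radical may abstract hydrogen before ring closure, and the hydroxybenzophenone chromophore may quench the excited photocatalyst. Fallback with known chemistry, setting out from 6: selective O-alkylation of the 4-OH with 3-chloro-3-methylbut-1-yne (K2CO3, KI, CuI (cat.), acetone, reflux) should give the aryl propargyl ether [4-(allyloxy)phenyl]{2,6-dihydroxy-4-[(2-methylbut-3-yn-2-yl)oxy]phenyl}methanone F1. Heating in xylene at 130 °C should then bring about the aromatic propargyl Claisen rearrangement, 1,5-hydrogen shift and oxa-6π electrocyclisation onto either of the two equivalent ortho carbons. The route is rejoined at 15.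

2. Step 7. Alkylation may occur at a phenoxide oxygen instead of carbon, and a second alkylation with dearomatisation may follow. Fallback, setting out from 15: Friedel–Crafts prenylation of the neutral phenol with 2-methylbut-3-en-2-ol and BF3·OEt2 in dioxane at 25 °C, in which the prenyl cation attacks the only free carbon of ring A. This leads directly to 17 and makes no new compound (F0).

3. Step 3. Substitution at the tertiary bromide by a weakly nucleophilic, carbonyl-conjugated phenoxide may be slow, with competing E2 elimination of the bromoester and incomplete conversion. Fallback, setting out from 6: Bargellini reaction with 1,1,1-trichloro-2-methylpropan-2-ol and NaOH in acetone (0 °C → 25 °C, then HCl), in which the non-chelated phenoxide opens the gem-dichloroepoxide formed in situ at its tertiary carbon. This gives the acid directly, rejoins the route at 9 and makes no new compound (F0).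

**Further compounds**

F1 | step 6 | [4-(allyloxy)phenyl]{2,6-dihydroxy-4-[(2-methylbut-3-yn-2-yl)oxy]phenyl}methanone | C#CC(C)(C)Oc1cc(O)c(c(O)c1)C(=O)c1ccc(OCC=C)cc1
F0 | step 7 | none | none
F0 | step 3 | none | none
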